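**Strategy.** The cyclohexene is disconnected at the C6–C1 bond (C1 = CHOBz beside the quaternary carbon, C2=C3, C4 = CHOBz, C5 = CHOH, C6 = C(OH)CH2OH, C7 = CH2OH). The feature exploited is the α-oxygenated quaternary C6, whose C7 can be read as a carboxyl and which stands 1,4 to alkene carbon C3. An Ireland–Claisen rearrangement of a δ-lactone silyl ketene acetal forms C6–C1, breaks the ring C3–O bond and delivers the carbocycle, the quaternary centre and C1 in one operation. The precursor is a D-mannono-1,5-lactone (2,3-acetonide, 4-O-PMB) carrying a geometrically pure (E)-2-(PMB-oxy)vinyl group on its δ-carbon, made by Takai iodoolefination and stereoretentive CuI-catalysed etherification.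

Key step: step 11

Remark: hemiacetals 9 and 18 and silyl acetals 11, 12, 13, 15 and 17 are treated as anomeric mixtures (anomeric carbon undefined in the SMILES; it becomes the lactone carbonyl of 19). Carbohydrate numbering is used up to 21 (sugar C1, C2, C3, C4, C5 and the two vinyl carbons C6, C7 become target C7, C6, C5, C4, C3, C2, C1); target numbering is used from 22 on.

**Step 1**
Reactants: 1 D-mannose; 2 allyl alcohol
Product: 3 allyl α-D-mannopyranoside
Conditions: allyl alcohol (solvent), AcCl (cat.), 70 °C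
Reagents that add atoms: allyl alcohol, C=CCO
Why: Fischer glycosidation under thermodynamic control should give mainly the α-pyranoside, since the anomeric effect and the axial C2 oxygen of mannose both favour the axial glycoside; this centre is only a temporary mask.

**Step 2**
Reactants: 3 allyl α-D-mannopyranoside; 4 4-methoxybenzaldehyde dimethyl acetal; 5 2,2-dimethoxypropane
Product: 7 allyl 2,3-O-isopropylidene-4,6-O-[(R)-4-methoxybenzylidene]-α-D-mannopyranoside, via 4,6-O-arylidene diol 6 (not isolated)
Conditions: 4 (1.05 equiv), CSA (cat.), DMF, 50 °C, 150 mbar; then 5, rt; Et3N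
Reagents that add atoms: 4-methoxybenzaldehyde dimethyl acetal, COc1ccc(C(OC)OC)cc1; 2,2-dimethoxypropane, COC(C)(C)OC
Why: Acid-catalysed transacetalisation under thermodynamic control: the 4,6-diol closes the trans-fused 1,3-dioxane with equatorial aryl (acetal carbon R), and the remaining cis-2,3-diol then takes the isopropylidene ketal as a cis-fused dioxolane.

**Step 3**
Reactants: 7 allyl 2,3-O-isopropylidene-4,6-O-[(R)-4-methoxybenzylidene]-α-D-mannopyranoside
Product: 9 2,3-O-isopropylidene-4,6-O-[(R)-4-methoxybenzylidene]-D-mannopyranose, via prop-1-enyl glycoside 8 (not isolated)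
Conditions: [Ir(cod)(PMePh2)2]PF6 (cat., H2-activated), THF, rt; then I2, NaHCO3, THF/H2O, 0 °C → rt
Reagents that add atoms: none
Why: Allyl-to-propenyl isomerisation catalysed by [Ir(cod)(PMePh2)2]PF6, followed by iodonium-induced hydrolysis of the enol ether, is the standard two-stage anomeric deallylation and should spare both acetals under these buffered conditions.

**Step 4**
Reactants: 9 2,3-O-isopropylidene-4,6-O-[(R)-4-methoxybenzylidene]-D-mannopyranose; 10 chlorotriisopropylsilane
Product: 11 triisopropylsilyl 2,3-O-isopropylidene-4,6-O-[(R)-4-methoxybenzylidene]-D-mannopyranoside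
Conditions: iPr3SiCl, imidazole, DMAP (cat.), DMF, rt
Reagents that add atoms: chlorotriisopropylsilane, CC(C)[Si](Cl)(C(C)C)C(C)C
Why: O-Silylation of the hemiacetal hydroxyl gives a hydride- and base-stable anomeric mask that fluoride can later remove in the presence of an enol ether.

**Step 5**
Reactants: 11 triisopropylsilyl 2,3-O-isopropylidene-4,6-O-[(R)-4-methoxybenzylidene]-D-mannopyranoside
Product: 12 triisopropylsilyl 2,3-O-isopropylidene-4-O-(4-methoxybenzyl)-D-mannopyranoside
Conditions: iBu2AlH, toluene, −40 → 0 °C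
Reagents that add atoms: none
Why: Regioselective reductive opening of the arylidene acetal: aluminium coordinates the less hindered O6, the C–O6 bond ionises and hydride is delivered to the oxocarbenium ion, leaving the PMB ether on O4 and the primary alcohol free, while the less easily ionised ketal and silyl acetal should survive.

**Step 6**
Reactants: 12 triisopropylsilyl 2,3-O-isopropylidene-4-O-(4-methoxybenzyl)-D-mannopyranoside
Product: 13 triisopropylsilyl 2,3-O-isopropylidene-4-O-(4-methoxybenzyl)-D-manno-hexodialdo-1,5-pyranoside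
Conditions: Dess–Martin periodinane, NaHCO3, CH2Cl2, 0 °C → rt
Reagents that add atoms: none
Why: Dess–Martin oxidation is non-basic, so the α-alkoxy aldehyde should form without C5 epimerisation or β-elimination of the 4-O-PMB group; it is used directly.

**Step 7**
Reactants: 13 triisopropylsilyl 2,3-O-isopropylidene-4-O-(4-methoxybenzyl)-D-manno-hexodialdo-1,5-pyranoside; 14 iodoform
Product: 15 triisopropylsilyl (E)-6,7-dideoxy-7-iodo-2,3-O-isopropylidene-4-O-(4-methoxybenzyl)-D-manno-hept-6-enopyranoside
Conditions: CrCl2, CHI3, THF/1,4-dioxane, 0 °C → rt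
Reagents that add atoms: iodoform, IC(I)I
Why: Takai iodoolefination: the geminal dichromium species from CHI3 and CrCl2 adds to the aldehyde and eliminates with high E selectivity under non-basic conditions, fixing the alkene geometry that later decides C1.

**Step 8**
Reactants: 15 triisopropylsilyl (E)-6,7-dideoxy-7-iodo-2,3-O-isopropylidene-4-O-(4-methoxybenzyl)-D-manno-hept-6-enopyranoside; 16 4-methoxybenzyl alcohol
Product: 17 triisopropylsilyl (E)-6-deoxy-2,3-O-isopropylidene-4,7-di-O-(4-methoxybenzyl)-D-manno-hept-6-enopyranoside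
Conditions: CuI (cat.), 3,4,7,8-tetramethyl-1,10-phenanthroline (cat.), Cs2CO3, toluene, 80 °C
Reagents that add atoms: 4-methoxybenzyl alcohol, COc1ccc(CO)cc1
Why: Ullmann-type CuI-catalysed O-vinylation of a primary alcohol by an alkenyl iodide proceeds with retention of alkene geometry, and the substrate at this stage carries only acetal, ether and hindered silyl groups that should tolerate carbonate base.

**Step 9**
Reactants: 17 triisopropylsilyl (E)-6-deoxy-2,3-O-isopropylidene-4,7-di-O-(4-methoxybenzyl)-D-manno-hept-6-enopyranoside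
Product: 18 (E)-6-deoxy-2,3-O-isopropylidene-4,7-di-O-(4-methoxybenzyl)-D-manno-hept-6-enopyranose
Conditions: Bu4NF, AcOH, THF, 0 °C
Reagents that add atoms: none
Why: Fluoride desilylation of the anomeric silyl acetal, buffered with acetic acid, should free the hemiacetal without harming the acid-labile enol ether, the PMB ether or the ketal.

**Step 10**
Reactants: 18 (E)-6-deoxy-2,3-O-isopropylidene-4,7-di-O-(4-methoxybenzyl)-D-manno-hept-6-enopyranose
Product: 19 (E)-6-deoxy-2,3-O-isopropylidene-4,7-di-O-(4-methoxybenzyl)-D-manno-hept-6-enono-1,5-lactone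
Conditions: nPr4N[RuO4] (cat.), N-methylmorpholine N-oxide, 4 Å MS, CH2Cl2, rt
Reagents that add atoms: none
Why: Ley–Griffith oxidation of the lactol to the lactone is neutral; the δ-lactone cannot translactonise because O4 is blocked, and the product (an open-chain analogue of a 3-O-acyl glycal) is kept away from acid.

**Step 11**
Reactants: 19 (E)-6-deoxy-2,3-O-isopropylidene-4,7-di-O-(4-methoxybenzyl)-D-manno-hept-6-enono-1,5-lactone; 20 chlorotrimethylsilane
Product: 23 5,6-O-isopropylidene-1,4-bis(4-methoxybenzyloxy)cyclohex-2-ene-6-carboxylic acid (CO2H, C1–O and C4–O on one face; C5–O and C6–O on the other), via silyl ketene acetal 21 (not isolated), via trimethylsilyl ester 22 (not isolated)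
Conditions: Me3SiCl/Et3N, LiN(SiMe3)2, THF, −78 °C → rt; toluene, 80 °C; then H2O/THF (pH 5 buffer)
Reagents that add atoms: none
Why: LiN(SiMe3)2 deprotonates sugar C2 in the presence of Me3SiCl, so the enolate is O-silylated at once to the endocyclic, geometrically fixed silyl ketene acetal 21, which on warming undergoes a concerted suprafacial [3,3]-sigmatropic shift (Ireland–Claisen rearrangement) that forms sugar C2–C7 (target C6–C1), breaks C5–O5 and leaves the C5=C6 alkene (target C3=C2); hydrolysis of silyl ester 22 gives 23. The closest known reaction type is the Ireland–Claisen ring contraction of ω-alkenyl lactone silyl ketene acetals to cycloalkene carboxylic acids. The six-membered carbocycle closes pericyclically across the 1,4-positions of the lactone through a boat, bicyclo[2.2.2]octane-like transition state whose three bridges are the lactone C(=O)–O unit, the C3–C4 unit and the vinyl unit (a ring contraction, not a polar exo or endo closure). Target C6 is controlled by the sugar C5 stereocentre: the vinyl group can reach the enol carbon only from its own face, so the carboxyl stays on the face of the former lactone bridge, cis to the C4 oxygen and trans to the ketal oxygens, which remain cis-fused. Target C1 is controlled by the E geometry of the enol ether in the enforced boat, which places the C1 oxygen cis to the carboxyl. The step needs an exclusive boat pathway from a geometrically pure E-enol ether without β-elimination or ionisation: the lactone tether excludes a chair, the dioxolane holds the C3–O bond in the enolate plane, in-situ silylation keeps free enolate minimal, and neutral thermal conditions avoid heterolysis of the doubly activated allylic C–O bond.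

**Step 12**
Reactants: 23 5,6-O-isopropylidene-1,4-bis(4-methoxybenzyloxy)cyclohex-2-ene-6-carboxylic acid
Product: 24 6-(hydroxymethyl)-5,6-O-isopropylidene-1,4-bis(4-methoxybenzyloxy)cyclohex-2-ene
Conditions: LiAlH4, THF, 0 → 65 °C
Reagents that add atoms: none
Why: LiAlH4 reduction of the carboxylic acid to the primary alcohol; ethers, ketal and the isolated alkene are inert and no stereocentre is touched.

**Step 13**
Reactants: 24 6-(hydroxymethyl)-5,6-O-isopropylidene-1,4-bis(4-methoxybenzyloxy)cyclohex-2-ene; 25 tert-butylchlorodimethylsilane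
Product: 26 C7-O-tert-butyldimethylsilyl ether of 24
Conditions: tBuMe2SiCl, imidazole, DMF, rt
Reagents that add atoms: tert-butylchlorodimethylsilane, CC(C)(C)[Si](C)(C)Cl
Why: O-Silylation of the only free hydroxyl masks C7–OH with a group that the final acid step removes together with the ketal.

**Step 14**
Reactants: 26 C7-O-tert-butyldimethylsilyl ether of 24
Product: 27 C1,C4-diol (5,6-O-isopropylidene, C7-O-silyl)
Conditions: DDQ, CH2Cl2/aq. pH 7 buffer, 0 °C
Reagents that add atoms: none
Why: Oxidative PMB cleavage by DDQ (hydride abstraction to the oxocarbenium ion, then hydrolysis) should unveil both allylic alcohols while silyl ether, ketal and alkene remain.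

**Step 15**
Reactants: 27 C1,C4-diol; 28 benzoyl chloride
Product: 29 C1,C4-dibenzoate (5,6-O-isopropylidene, C7-O-silyl)
Conditions: BzCl, pyridine, DMAP (cat.), CH2Cl2, 0 °C → rt
Reagents that add atoms: benzoyl chloride, O=C(Cl)c1ccccc1
Why: DMAP-catalysed acylation; every other oxygen is blocked, so only C1–O and C4–O are benzoylated.

**Step 16**
Reactants: 29 C1,C4-dibenzoate
Product: 30 [(1S,4R,5S,6S)-4-(benzoyloxy)-5,6-dihydroxy-6-(hydroxymethyl)cyclohex-2-en-1-yl] benzoate (target)
Conditions: CF3CO2H/H2O (9:1), 0 °C → rt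
Reagents that add atoms: none
Why: Acid hydrolysis removes the isopropylidene ketal and the primary silyl ether in one operation; benzoates are stable to cold aqueous acid, and acyl migration, which is base-promoted, should stay slow.

**Compound list**
1 | D-mannose | OC[C@H]1OC(O)[C@@H](O)[C@@H](O)[C@@H]1O | starting material
2 | allyl alcohol | C=CCO | starting material
3 | allyl α-D-mannopyranoside | C=CCO[C@H]1O[C@H](CO)[C@@H](O)[C@H](O)[C@@H]1O | intermediate
4 | 4-methoxybenzaldehyde dimethyl acetal | COc1ccc(C(OC)OC)cc1 | starting material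
5 | 2,2-dimethoxypropane | COC(C)(C)OC | starting material
6 | allyl 4,6-O-[(R)-4-methoxybenzylidene]-α-D-mannopyranoside | C=CCO[C@H]1O[C@@H]2CO[C@@H](c3ccc(OC)cc3)O[C@H]2[C@H](O)[C@@H]1O | intermediate (not isolated)
7 | allyl 2,3-O-isopropylidene-4,6-O-[(R)-4-methoxybenzylidene]-α-D-mannopyranoside | C=CCO[C@H]1O[C@@H]2CO[C@@H](c3ccc(OC)cc3)O[C@H]2[C@@H]4OC(C)(C)O[C@H]14 | intermediate
8 | (E)-prop-1-enyl 2,3-O-isopropylidene-4,6-O-[(R)-4-methoxybenzylidene]-α-D-mannopyranoside | C/C=C/O[C@H]1O[C@@H]2CO[C@@H](c3ccc(OC)cc3)O[C@H]2[C@@H]4OC(C)(C)O[C@H]14 | intermediate (not isolated)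
9 | 2,3-O-isopropylidene-4,6-O-[(R)-4-methoxybenzylidene]-D-mannopyranose (anomeric mixture) | OC1O[C@@H]2CO[C@@H](c3ccc(OC)cc3)O[C@H]2[C@@H]4OC(C)(C)O[C@H]14 | intermediate
10 | chlorotriisopropylsilane | CC(C)[Si](Cl)(C(C)C)C(C)C | starting material
11 | triisopropylsilyl 2,3-O-isopropylidene-4,6-O-[(R)-4-methoxybenzylidene]-D-mannopyranoside (anomeric mixture) | CC(C)[Si](OC1O[C@@H]2CO[C@@H](c3ccc(OC)cc3)O[C@H]2[C@@H]4OC(C)(C)O[C@H]14)(C(C)C)C(C)C | intermediate
12 | triisopropylsilyl 2,3-O-isopropylidene-4-O-(4-methoxybenzyl)-D-mannopyranoside | CC(C)[Si](OC1O[C@H](CO)[C@@H](OCc2ccc(OC)cc2)[C@@H]3OC(C)(C)O[C@H]13)(C(C)C)C(C)C | intermediate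
13 | triisopropylsilyl 2,3-O-isopropylidene-4-O-(4-methoxybenzyl)-D-manno-hexodialdo-1,5-pyranoside | CC(C)[Si](OC1O[C@H](C=O)[C@@H](OCc2ccc(OC)cc2)[C@@H]3OC(C)(C)O[C@H]13)(C(C)C)C(C)C | intermediate
14 | iodoform | IC(I)I | starting material
15 | triisopropylsilyl (E)-6,7-dideoxy-7-iodo-2,3-O-isopropylidene-4-O-(4-methoxybenzyl)-D-manno-hept-6-enopyranoside | CC(C)[Si](OC1O[C@H](/C=C/I)[C@@H](OCc2ccc(OC)cc2)[C@@H]3OC(C)(C)O[C@H]13)(C(C)C)C(C)C | intermediate
16 | 4-methoxybenzyl alcohol | COc1ccc(CO)cc1 | starting material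
17 | triisopropylsilyl (E)-6-deoxy-2,3-O-isopropylidene-4,7-di-O-(4-methoxybenzyl)-D-manno-hept-6-enopyranoside | CC(C)[Si](OC1O[C@H](/C=C/OCc2ccc(OC)cc2)[C@@H](OCc2ccc(OC)cc2)[C@@H]3OC(C)(C)O[C@H]13)(C(C)C)C(C)C | intermediate
18 | (E)-6-deoxy-2,3-O-isopropylidene-4,7-di-O-(4-methoxybenzyl)-D-manno-hept-6-enopyranose (anomeric mixture) | OC1O[C@H](/C=C/OCc2ccc(OC)cc2)[C@@H](OCc2ccc(OC)cc2)[C@@H]3OC(C)(C)O[C@H]13 | intermediate
19 | (E)-6-deoxy-2,3-O-isopropylidene-4,7-di-O-(4-methoxybenzyl)-D-manno-hept-6-enono-1,5-lactone (key-step precursor) | O=C1O[C@H](/C=C/OCc3ccc(OC)cc3)[C@@H](OCc3ccc(OC)cc3)[C@@H]2OC(C)(C)O[C@H]12 | intermediate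
20 | chlorotrimethylsilane | C[Si](C)(C)Cl | starting material
21 | 1-O-trimethylsilyl ketene acetal of 19 (endocyclic C1=C2) | C[Si](C)(C)OC=1O[C@H](/C=C/OCc3ccc(OC)cc3)[C@@H](OCc3ccc(OC)cc3)[C@@H]2OC(C)(C)OC=12 | intermediate (not isolated)
22 | trimethylsilyl ester of 23 | COc1ccc(CO[C@H]2C=C[C@@H](OCc3ccc(OC)cc3)[C@H](OC4(C)C)[C@@]2(O4)C(=O)O[Si](C)(C)C)cc1 | intermediate (not isolated)
23 | 5,6-O-isopropylidene-1,4-bis(4-methoxybenzyloxy)cyclohex-2-ene-6-carboxylic acid, ring configuration as in 30 (key-step product) | COc1ccc(CO[C@H]2C=C[C@@H](OCc3ccc(OC)cc3)[C@H](OC4(C)C)[C@@]2(O4)C(=O)O)cc1 | intermediate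
24 | 6-(hydroxymethyl)-5,6-O-isopropylidene-1,4-bis(4-methoxybenzyloxy)cyclohex-2-ene, configuration as in 30 | COc1ccc(CO[C@H]2C=C[C@@H](OCc3ccc(OC)cc3)[C@H](OC4(C)C)[C@@]2(O4)CO)cc1 | intermediate
25 | tert-butylchlorodimethylsilane | CC(C)(C)[Si](C)(C)Cl | starting material
26 | C7-O-tert-butyldimethylsilyl ether of 24 | COc1ccc(CO[C@H]2C=C[C@@H](OCc3ccc(OC)cc3)[C@H](OC4(C)C)[C@@]2(O4)CO[Si](C)(C)C(C)(C)C)cc1 | intermediate
27 | 6-[(tert-butyldimethylsilyloxy)methyl]-5,6-O-isopropylidene-cyclohex-2-ene-1,4-diol, configuration as in 30 | O[C@H]1C=C[C@@H](O)[C@H](OC2(C)C)[C@@]1(O2)CO[Si](C)(C)C(C)(C)C | intermediate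
28 | benzoyl chloride | O=C(Cl)c1ccccc1 | starting material
29 | 1,4-di-O-benzoyl derivative of 27 | O=C(O[C@H]1C=C[C@@H](OC(=O)c2ccccc2)[C@H](OC3(C)C)[C@@]1(O3)CO[Si](C)(C)C(C)(C)C)c1ccccc1 | intermediate
30 | [(1S,4R,5S,6S)-4-(benzoyloxy)-5,6-dihydroxy-6-(hydroxymethyl)cyclohex-2-en-1-yl] benzoate | O=C(O[C@H]1C=C[C@@H](OC(=O)c2ccccc2)[C@H](O)[C@@]1(O)CO)c1ccccc1 | target

**Step count.** Total: 16 steps. Longest linear sequence: 16 steps (D-mannose 1 → 30).

**Steps most likely to fail**

1. Step 11 (Ireland–Claisen ring contraction). What may go wrong: desilylation or heterolysis of the doubly activated allylic C–O bond of the ketene acetal outrunning the strained boat rearrangement, with loss of material or erosion of the C1 configuration. Fallback: the fallback sets out from lactone 19 and performs the ring contraction at the aldehyde oxidation level, without a silyl ketene acetal. The enolate of 19 is trapped as the ketene acetal diphenyl phosphate F1 (KN(SiMe3)2, (PhO)2P(O)Cl, THF/HMPA, −78 °C). F1 is reduced to the cyclic enol ether F2 (Pd(PPh3)4, Bu3SnH, LiCl, THF). This robust 6-alkenyl dihydropyran is heated (o-dichlorobenzene, 180 °C) in a neutral thermal Claisen rearrangement, a reaction known for vinyl-substituted glycals, and should give the cyclohexenecarbaldehyde F3 by the same boat topology. NaBH4 (MeOH, 0 °C) then gives alcohol 24, where the route is rejoined; step 12 is skipped.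

2. Step 8 (CuI-catalysed O-vinylation). What may go wrong: base- or heat-induced loss of the anomeric silyl group, or E/Z scrambling during C–O coupling. Fallback: the fallback sets out from aldehyde 13 and builds the enol ether by Horner–Wittig olefination. The reagent [(4-methoxybenzyloxy)methyl]diphenylphosphine oxide F4 is made from commercial (hydroxymethyl)diphenylphosphine oxide, NaH and 4-methoxybenzyl chloride. It is lithiated (LiN(iPr)2, THF, −78 °C) and added to 13. The two threo β-hydroxy phosphine oxides F5 and F6 (epimeric at both new centres) are separated from the other diastereomers on silica. Stereospecific syn elimination (KH, THF) of either one gives the E-enol ether 17, where the route is rejoined; steps 7 and 8 are bypassed.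

3. Step 7 (Takai iodoolefination). What may go wrong: incomplete E selectivity, or C5 epimerisation/β-elimination of the α-alkoxy aldehyde in the Lewis-acidic CrCl2/CrCl3 medium, which would pass on as a C1 epimer after step 11. Fallback: the fallback sets out from aldehyde 13. Corey–Fuchs homologation (CBr4, PPh3, Et3N, CH2Cl2, 0 °C) gives the dibromoalkene F7. n-BuLi (THF, −78 °C) converts it into the terminal alkyne F8. Hydrozirconation–iodination (Cp2Zr(H)Cl, THF, rt; then I2, 0 °C) delivers only the E-alkenyl iodide 15, where the route is rejoined.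

**Further compounds**
F1 | step 11 | ketene acetal diphenyl phosphate of lactone 19 | O=P(Oc1ccccc1)(Oc1ccccc1)OC=1O[C@H](/C=C/OCc3ccc(OC)cc3)[C@@H](OCc3ccc(OC)cc3)[C@@H]2OC(C)(C)OC=12
F2 | step 11 | cyclic enol ether (1,5-anhydro-1-ene analogue of 19, H at C1) | C=1O[C@H](/C=C/OCc3ccc(OC)cc3)[C@@H](OCc3ccc(OC)cc3)[C@@H]2OC(C)(C)OC=12
F3 | step 11 | 5,6-O-isopropylidene-1,4-bis(4-methoxybenzyloxy)cyclohex-2-ene-6-carbaldehyde | COc1ccc(CO[C@H]2C=C[C@@H](OCc3ccc(OC)cc3)[C@H](OC4(C)C)[C@@]2(O4)C=O)cc1
F4 | step 8 | [(4-methoxybenzyloxy)methyl]diphenylphosphine oxide | COc1ccc(COCP(=O)(c2ccccc2)c2ccccc2)cc1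
F5 | step 8 | threo β-hydroxy phosphine oxide adduct of 13 (first C6 epimer) | CC(C)[Si](OC1O[C@H]([C@@H](O)[C@@H](OCc2ccc(OC)cc2)P(=O)(c2ccccc2)c2ccccc2)[C@@H](OCc2ccc(OC)cc2)[C@@H]3OC(C)(C)O[C@H]13)(C(C)C)C(C)C
F6 | step 8 | threo β-hydroxy phosphine oxide adduct of 13 (second C6 epimer) | CC(C)[Si](OC1O[C@H]([C@H](O)[C@H](OCc2ccc(OC)cc2)P(=O)(c2ccccc2)c2ccccc2)[C@@H](OCc2ccc(OC)cc2)[C@@H]3OC(C)(C)O[C@H]13)(C(C)C)C(C)C
F7 | step 7 | triisopropylsilyl 7,7-dibromo-6,7-dideoxy-2,3-O-isopropylidene-4-O-(4-methoxybenzyl)-D-manno-hept-6-enopyranoside | CC(C)[Si](OC1O[C@H](C=C(Br)Br)[C@@H](OCc2ccc(OC)cc2)[C@@H]3OC(C)(C)O[C@H]13)(C(C)C)C(C)C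
F8 | step 7 | triisopropylsilyl 6,7-dideoxy-2,3-O-isopropylidene-4-O-(4-methoxybenzyl)-D-manno-hept-6-ynopyranoside | CC(C)[Si](OC1O[C@H](C#C)[C@@H](OCc2ccc(OC)cc2)[C@@H]3OC(C)(C)O[C@H]13)(C(C)C)C(C)C
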